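**Plan**

- Retrosynthesis: (a) cut the C5–propenyl bond of ring A (Suzuki coupling of a C5 bromide); (b) trace the C3 methyl back to an ester carbon (CO2Et → CH2OH → CH2OTs → CH3); (c) cut the C2–C3 bond of the dihydrofuran ring (ring C) by a carbene C–H insertion; (d) cut the aryl–C(N2) bond and (e) the O1–CH2 ether bond.
- Enabling feature: C2 is both benzylic to ring B and bound to O1. In the ring-opened precursor it is an ArCH2–O group whose doubly activated C–H lies in 1,5-relation (C3–C3a–C7a–O1–C2) to a carbene at C3. The one-carbon substituent on C3 can sit at the ester level, which makes that carbene a donor/acceptor carbene.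
- Forward: the ring B benzylic alcohol and the ring A iodophenol are joined through O1 (Mitsunobu). The diazo ester is placed on the ortho carbon (future C3) by palladium coupling. Ring C closes by enantioselective insertion. Then ester → methyl, MOM removal, and propenyl last.
- Stereochemistry: C2 (S) comes from the chiral dirhodium carboxylate in the insertion. C3 forms cis (kinetic) and is then set trans (S in the target) by base equilibration of the ester, with C2 as the reference. The E alkene comes from the E-propenylboronate.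

Key step: step 6

Assumption: the sense of induction of N-phthaloyl-tert-leucinate dirhodium catalysts with 2-(benzyloxy)phenyl diazoacetates (S ligand → 2R series) is taken to hold for 8, so the R ligand is used for 2S; if the sense proved opposite, the antipodal catalyst would be used with no other change.

Step 1
Reactants: 1 3-hydroxy-4,5-dimethoxybenzaldehyde
Product: 2 3,4-dimethoxy-5-(methoxymethoxy)benzaldehyde
Conditions: MOMCl, iPr2NEt, CH2Cl2, 0 °C to rt
Reagents that add atoms: chloromethyl methyl ether (MOMCl), COCCl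
Why: O-alkylation of the phenol by the reactive chloromethyl ether (MOM protection) gives an acetal that should survive every basic, hydridic and metal-mediated step ahead and leave under mild acid.

Step 2
Reactants: 2 3,4-dimethoxy-5-(methoxymethoxy)benzaldehyde
Product: 3 [3,4-dimethoxy-5-(methoxymethoxy)phenyl]methanol
Conditions: NaBH4, MeOH, 0 °C
Reagents that add atoms: none
Why: Borohydride reduction of the aryl aldehyde to the benzylic alcohol; the MOM acetal is inert.

Step 3
Reactants: 4 4-bromo-2-methoxyphenol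
Product: 5 4-bromo-2-iodo-6-methoxyphenol
Conditions: NIS (1.05 equiv), TsOH·H2O (10 mol%), MeCN, 0 °C to rt
Reagents that add atoms: N-iodosuccinimide, O=C1CCC(=O)N1I
Why: Electrophilic aromatic iodination directed by the free hydroxyl; its para position is blocked by bromine and one ortho position by methoxy, so the only hydroxyl-activated site is C6.

Step 4
Reactants: 5 4-bromo-2-iodo-6-methoxyphenol; 3 [3,4-dimethoxy-5-(methoxymethoxy)phenyl]methanol
Product: 6 5-bromo-2-{[3,4-dimethoxy-5-(methoxymethoxy)phenyl]methoxy}-1-iodo-3-methoxybenzene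
Conditions: PPh3, DIAD, THF, 0 °C to rt
Reagents that add atoms: none
Why: Mitsunobu etherification of the acidic phenol with the primary benzylic alcohol forms the O1–CH2 bond under neutral conditions and avoids isolating a labile electron-rich benzyl halide.

Step 5
Reactants: 6 5-bromo-2-{[3,4-dimethoxy-5-(methoxymethoxy)phenyl]methoxy}-1-iodo-3-methoxybenzene; 7 ethyl diazoacetate
Product: 8 ethyl 2-(5-bromo-2-{[3,4-dimethoxy-5-(methoxymethoxy)phenyl]methoxy}-3-methoxyphenyl)-2-diazoacetate
Conditions: Pd(PPh3)4 (5 mol%), Ag2CO3 (0.5 equiv), Et3N (1.3 equiv), toluene, rt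
Reagents that add atoms: none
Why: Cross-coupling of an aryl iodide with the C–H bond of a diazoacetate with retention of the diazo group (oxidative addition of zerovalent palladium at C–I at room temperature, which leaves C–Br alone, then silver-assisted iodide abstraction, palladation of the diazo carbon and reductive elimination).

Step 6
Reactants: 8 ethyl 2-(5-bromo-2-{[3,4-dimethoxy-5-(methoxymethoxy)phenyl]methoxy}-3-methoxyphenyl)-2-diazoacetate
Product: 9 ethyl (2S,3R)-5-bromo-2-[3,4-dimethoxy-5-(methoxymethoxy)phenyl]-7-methoxy-2,3-dihydro-1-benzofuran-3-carboxylate (2,3-cis)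
Conditions: Rh2(R-PTTL)4 (dirhodium tetrakis[N-phthaloyl-(R)-tert-leucinate], 1 mol%), toluene, −60 °C, slow addition of 8
Reagents that add atoms: none
Why: The divalent rhodium dimer decomposes the donor/acceptor diazo ester with loss of N2 to an electrophilic rhodium carbenoid at the future C3, which inserts through a concerted, asynchronous three-centre (hydride-shift-like) transition state into one C–H bond of the O–CH2–Ar group and so forms the C2–C3 bond. The closest known reaction type is the enantioselective intramolecular C–H insertion of 2-(benzyloxy)phenyl diazoacetates to cis-2-aryl-2,3-dihydrobenzofuran-3-carboxylates under dirhodium N-phthaloyl-tert-leucinate catalysis. Ring C closes as a five-membered ring by 1,5-insertion, the carbene carbon and the reacting C–H being linked through C3a, C7a and O1. C2 is controlled by the chiral catalyst, whose ligand wall selects one of the two enantiotopic benzylic hydrogens (R ligand chosen for 2S), while C3 arises 2,3-cis (3R) under kinetic control because aryl and ester lie on the same side in the compact transition state; this centre is corrected in step 7. The step needs site selectivity for the benzylic ether C–H over ylide formation at O1, attack on the aromatic rings and the methoxy or MOM C–H bonds; this is secured by geometry (only the O–CH2–Ar hydrogens are in 1,5-relation, an O1 ylide would need a four-membered ring) and by the double activation of that C–H by the oxygen lone pair and the electron-rich aryl, while low temperature and slow addition suppress carbene dimerisation.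

Step 7
Reactants: 9 ethyl (2S,3R)-5-bromo-2-[3,4-dimethoxy-5-(methoxymethoxy)phenyl]-7-methoxy-2,3-dihydro-1-benzofuran-3-carboxylate
Product: 10 ethyl (2S,3S)-5-bromo-2-[3,4-dimethoxy-5-(methoxymethoxy)phenyl]-7-methoxy-2,3-dihydro-1-benzofuran-3-carboxylate (2,3-trans)
Conditions: NaOEt (0.2 equiv), EtOH, rt
Reagents that add atoms: none
Why: Base-mediated epimerisation through the C3 ester enolate under thermodynamic control should give the more stable 2,3-trans ester; C2 is not touched and ethoxide in ethanol matches the ester.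

Step 8
Reactants: 10 ethyl (2S,3S)-5-bromo-2-[3,4-dimethoxy-5-(methoxymethoxy)phenyl]-7-methoxy-2,3-dihydro-1-benzofuran-3-carboxylate
Product: 11 {(2S,3R)-5-bromo-2-[3,4-dimethoxy-5-(methoxymethoxy)phenyl]-7-methoxy-2,3-dihydro-1-benzofuran-3-yl}methanol (2,3-trans)
Conditions: LiAlH4, THF, 0 °C
Reagents that add atoms: none
Why: Hydride reduction of the ester to the primary alcohol at 0 °C, where the aryl bromide, the MOM acetal and both stereocentres are untouched (the descriptor at C3 changes only through substituent priorities).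

Step 9
Reactants: 11 {(2S,3R)-5-bromo-2-[3,4-dimethoxy-5-(methoxymethoxy)phenyl]-7-methoxy-2,3-dihydro-1-benzofuran-3-yl}methanol
Product: 12 {(2S,3R)-5-bromo-2-[3,4-dimethoxy-5-(methoxymethoxy)phenyl]-7-methoxy-2,3-dihydro-1-benzofuran-3-yl}methyl 4-methylbenzenesulfonate
Conditions: TsCl, Et3N, DMAP (cat.), CH2Cl2, 0 °C to rt
Reagents that add atoms: 4-methylbenzenesulfonyl chloride, Cc1ccc(cc1)S(=O)(=O)Cl
Why: Sulfonylation of the primary alcohol activates the former ester carbon for deoxygenation.

Step 10
Reactants: 12 {(2S,3R)-5-bromo-2-[3,4-dimethoxy-5-(methoxymethoxy)phenyl]-7-methoxy-2,3-dihydro-1-benzofuran-3-yl}methyl 4-methylbenzenesulfonate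
Product: 13 (2S,3S)-5-bromo-2-[3,4-dimethoxy-5-(methoxymethoxy)phenyl]-7-methoxy-3-methyl-2,3-dihydro-1-benzofuran
Conditions: LiBHEt3, THF, 0 °C to rt
Reagents that add atoms: none
Why: SN2 displacement of the primary tosylate by the strongly nucleophilic, weakly basic triethylborohydride should turn CH2OTs into the C3 methyl group without elimination and without reducing the aryl bromide; no stereocentre is involved.

Step 11
Reactants: 13 (2S,3S)-5-bromo-2-[3,4-dimethoxy-5-(methoxymethoxy)phenyl]-7-methoxy-3-methyl-2,3-dihydro-1-benzofuran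
Product: 14 5-[(2S,3S)-5-bromo-7-methoxy-3-methyl-2,3-dihydro-1-benzofuran-2-yl]-2,3-dimethoxyphenol
Conditions: HCl (cat.), MeOH, rt to 40 °C
Reagents that add atoms: none
Why: Acid-catalysed methanolysis of the MOM acetal, done before the acid-sensitive propenyl group is present; any reversible ionisation at C2 would return to the thermodynamically preferred trans ring.

Step 12
Reactants: 14 5-[(2S,3S)-5-bromo-7-methoxy-3-methyl-2,3-dihydro-1-benzofuran-2-yl]-2,3-dimethoxyphenol; 15 4,4,5,5-tetramethyl-2-[(E)-prop-1-enyl]-1,3,2-dioxaborolane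
Product: 16 2,3-dimethoxy-5-{(2S,3S)-7-methoxy-3-methyl-5-[(E)-prop-1-enyl]-2,3-dihydro-1-benzofuran-2-yl}phenol (target)
Conditions: Pd(dppf)Cl2 (5 mol%), K2CO3 (3 equiv), 1,4-dioxane/H2O, 80 °C, degassed
Reagents that add atoms: none
Why: Suzuki–Miyaura coupling of the aryl bromide with the E-alkenylboronate proceeds with retention of alkene geometry and tolerates the free phenol as its phenoxide.

**Compound list**

1 | 3-hydroxy-4,5-dimethoxybenzaldehyde | COc1cc(C=O)cc(O)c1OC | starting material
2 | 3,4-dimethoxy-5-(methoxymethoxy)benzaldehyde | COCOc1cc(C=O)cc(OC)c1OC | intermediate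
3 | [3,4-dimethoxy-5-(methoxymethoxy)phenyl]methanol | COCOc1cc(CO)cc(OC)c1OC | intermediate
4 | 4-bromo-2-methoxyphenol | COc1cc(Br)ccc1O | starting material
5 | 4-bromo-2-iodo-6-methoxyphenol | COc1cc(Br)cc(I)c1O | intermediate
6 | 5-bromo-2-{[3,4-dimethoxy-5-(methoxymethoxy)phenyl]methoxy}-1-iodo-3-methoxybenzene | COc1cc(Br)cc(I)c1OCc1cc(OC)c(OC)c(OCOC)c1 | intermediate
7 | ethyl diazoacetate | CCOC(=O)C=[N+]=[N-] | starting material
8 | ethyl 2-(5-bromo-2-{[3,4-dimethoxy-5-(methoxymethoxy)phenyl]methoxy}-3-methoxyphenyl)-2-diazoacetate | CCOC(=O)C(=[N+]=[N-])c1cc(Br)cc(OC)c1OCc1cc(OC)c(OC)c(OCOC)c1 | intermediate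
9 | ethyl (2S,3R)-5-bromo-2-[3,4-dimethoxy-5-(methoxymethoxy)phenyl]-7-methoxy-2,3-dihydro-1-benzofuran-3-carboxylate (cis) | Brc1cc(OC)c2c(c1)[C@@H](C(=O)OCC)[C@@H](c1cc(OCOC)c(OC)c(OC)c1)O2 | intermediate
10 | ethyl (2S,3S)-5-bromo-2-[3,4-dimethoxy-5-(methoxymethoxy)phenyl]-7-methoxy-2,3-dihydro-1-benzofuran-3-carboxylate (trans) | Brc1cc(OC)c2c(c1)[C@H](C(=O)OCC)[C@@H](c1cc(OCOC)c(OC)c(OC)c1)O2 | intermediate
11 | {(2S,3R)-5-bromo-2-[3,4-dimethoxy-5-(methoxymethoxy)phenyl]-7-methoxy-2,3-dihydro-1-benzofuran-3-yl}methanol (trans) | Brc1cc(OC)c2c(c1)[C@H](CO)[C@@H](c1cc(OCOC)c(OC)c(OC)c1)O2 | intermediate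
12 | {(2S,3R)-5-bromo-2-[3,4-dimethoxy-5-(methoxymethoxy)phenyl]-7-methoxy-2,3-dihydro-1-benzofuran-3-yl}methyl 4-methylbenzenesulfonate (trans) | Brc1cc(OC)c2c(c1)[C@H](COS(=O)(=O)c1ccc(C)cc1)[C@@H](c1cc(OCOC)c(OC)c(OC)c1)O2 | intermediate
13 | (2S,3S)-5-bromo-2-[3,4-dimethoxy-5-(methoxymethoxy)phenyl]-7-methoxy-3-methyl-2,3-dihydro-1-benzofuran | Brc1cc(OC)c2c(c1)[C@H](C)[C@@H](c1cc(OCOC)c(OC)c(OC)c1)O2 | intermediate
14 | 5-[(2S,3S)-5-bromo-7-methoxy-3-methyl-2,3-dihydro-1-benzofuran-2-yl]-2,3-dimethoxyphenol | Brc1cc(OC)c2c(c1)[C@H](C)[C@@H](c1cc(O)c(OC)c(OC)c1)O2 | intermediate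
15 | 4,4,5,5-tetramethyl-2-[(E)-prop-1-enyl]-1,3,2-dioxaborolane | C/C=C/B1OC(C)(C)C(C)(C)O1 | starting material
16 | 2,3-dimethoxy-5-{(2S,3S)-7-methoxy-3-methyl-5-[(E)-prop-1-enyl]-2,3-dihydro-1-benzofuran-2-yl}phenol | C/C=C/c1cc(OC)c2c(c1)[C@H](C)[C@@H](c1cc(O)c(OC)c(OC)c1)O2 | target

**Count and risks**

Total step count: 12. Longest linear sequence: 11 steps (1 → 2 → 3 → 6 → 8 → 9 → 10 → 11 → 12 → 13 → 14 → 16).

Steps most likely to fail:

Step 5. The coupling may stall at the ortho-alkoxy-hindered aryl iodide, or the diazo ester formed may be decomposed by palladium (carbene dimerisation or further coupling). The fallback sets out from 6 and returns at 8, building the diazo group from a ketone instead of by C–H coupling. Iodine–magnesium exchange of 6 (iPrMgCl·LiCl, THF, −40 °C, selective over bromine) and trapping with diethyl oxalate would give ethyl 2-(5-bromo-2-{[3,4-dimethoxy-5-(methoxymethoxy)phenyl]methoxy}-3-methoxyphenyl)-2-oxoacetate F1. Condensation with TsNHNH2 (EtOH, 60 °C) would give its 4-methylbenzenesulfonylhydrazone F2. Elimination of sulfinate with DBU (CH2Cl2, rt; Bamford–Stevens type) should give 8.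

Step 6. The two enantiotopic benzylic hydrogens may be discriminated incompletely, since the extra ortho methoxy group and the ethyl ester move the substrate away from the closest cases, which would leave 9 and hence 10 of insufficient enantiomeric purity. The fallback sets out from 10 and returns at 11, securing absolute configuration by classical resolution instead of by the catalyst alone. Saponification of 10 (LiOH, THF/H2O) would give (2S,3S)-5-bromo-2-[3,4-dimethoxy-5-(methoxymethoxy)phenyl]-7-methoxy-2,3-dihydro-1-benzofuran-3-carboxylic acid F3. This would be crystallised to purity as its 1-phenylethylammonium salt F4 (whichever amine enantiomer gives the less soluble salt with the (2S,3S) acid is taken). Acidification and reduction of the freed acid with BH3·THF should give 11.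

Step 7. The C3 enolate may expel the O1 phenoxide (E1cB ring opening) instead of simply reprotonating, and reversible reclosure would erode the C2 configuration. The fallback sets out from 8 and returns at 14. It lets the catalyst set C3 and corrects C2 by acid instead of correcting C3 by base.
- Insertion of 8 with the antipodal catalyst Rh2(S-PTTL)4 would give ethyl (2R,3S)-5-bromo-2-[3,4-dimethoxy-5-(methoxymethoxy)phenyl]-7-methoxy-2,3-dihydro-1-benzofuran-3-carboxylate F5 (cis, enantiomer of 9).
- LiAlH4 would give the cis alcohol {(2R,3R)-5-bromo-2-[3,4-dimethoxy-5-(methoxymethoxy)phenyl]-7-methoxy-2,3-dihydro-1-benzofuran-3-yl}methanol F6.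
- TsCl/Et3N would give its 4-methylbenzenesulfonate F7.
- LiBHEt3 would give (2R,3S)-5-bromo-2-[3,4-dimethoxy-5-(methoxymethoxy)phenyl]-7-methoxy-3-methyl-2,3-dihydro-1-benzofuran F8 (cis).
- HCl/MeOH would give the cis phenol 5-[(2R,3S)-5-bromo-7-methoxy-3-methyl-2,3-dihydro-1-benzofuran-2-yl]-2,3-dimethoxyphenol F9.
- Treatment with CF3CO2H (or BF3·OEt2) in CH2Cl2 should ionise the C2–O1 bond reversibly to the para-methoxy-stabilised benzylic cation, and reclosure anti to the C3 methyl would invert C2 only and give trans 14.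

Further compounds

F1 | step 5 | ethyl 2-(5-bromo-2-{[3,4-dimethoxy-5-(methoxymethoxy)phenyl]methoxy}-3-methoxyphenyl)-2-oxoacetate | CCOC(=O)C(=O)c1cc(Br)cc(OC)c1OCc1cc(OC)c(OC)c(OCOC)c1
F2 | step 5 | ethyl 2-(5-bromo-2-{[3,4-dimethoxy-5-(methoxymethoxy)phenyl]methoxy}-3-methoxyphenyl)-2-[(4-methylbenzenesulfonyl)hydrazinylidene]acetate | CCOC(=O)C(=NNS(=O)(=O)c1ccc(C)cc1)c1cc(Br)cc(OC)c1OCc1cc(OC)c(OC)c(OCOC)c1
F3 | step 6 | (2S,3S)-5-bromo-2-[3,4-dimethoxy-5-(methoxymethoxy)phenyl]-7-methoxy-2,3-dihydro-1-benzofuran-3-carboxylic acid | Brc1cc(OC)c2c(c1)[C@H](C(=O)O)[C@@H](c1cc(OCOC)c(OC)c(OC)c1)O2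
F4 | step 6 | 1-phenylethylammonium (2S,3S)-5-bromo-2-[3,4-dimethoxy-5-(methoxymethoxy)phenyl]-7-methoxy-2,3-dihydro-1-benzofuran-3-carboxylate (the structure does not show the hand of the amine) | Brc1cc(OC)c2c(c1)[C@H](C(=O)[O-])[C@@H](c1cc(OCOC)c(OC)c(OC)c1)O2.CC([NH3+])c1ccccc1
F5 | step 7 | ethyl (2R,3S)-5-bromo-2-[3,4-dimethoxy-5-(methoxymethoxy)phenyl]-7-methoxy-2,3-dihydro-1-benzofuran-3-carboxylate (cis) | Brc1cc(OC)c2c(c1)[C@H](C(=O)OCC)[C@H](c1cc(OCOC)c(OC)c(OC)c1)O2
F6 | step 7 | {(2R,3R)-5-bromo-2-[3,4-dimethoxy-5-(methoxymethoxy)phenyl]-7-methoxy-2,3-dihydro-1-benzofuran-3-yl}methanol (cis) | Brc1cc(OC)c2c(c1)[C@H](CO)[C@H](c1cc(OCOC)c(OC)c(OC)c1)O2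
F7 | step 7 | {(2R,3R)-5-bromo-2-[3,4-dimethoxy-5-(methoxymethoxy)phenyl]-7-methoxy-2,3-dihydro-1-benzofuran-3-yl}methyl 4-methylbenzenesulfonate (cis) | Brc1cc(OC)c2c(c1)[C@H](COS(=O)(=O)c1ccc(C)cc1)[C@H](c1cc(OCOC)c(OC)c(OC)c1)O2
F8 | step 7 | (2R,3S)-5-bromo-2-[3,4-dimethoxy-5-(methoxymethoxy)phenyl]-7-methoxy-3-methyl-2,3-dihydro-1-benzofuran (cis) | Brc1cc(OC)c2c(c1)[C@H](C)[C@H](c1cc(OCOC)c(OC)c(OC)c1)O2
F9 | step 7 | 5-[(2R,3S)-5-bromo-7-methoxy-3-methyl-2,3-dihydro-1-benzofuran-2-yl]-2,3-dimethoxyphenol (cis) | Brc1cc(OC)c2c(c1)[C@H](C)[C@H](c1cc(O)c(OC)c(OC)c1)O2
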